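All runs come from a simulation with made-up constants; noise was put on by code.

A small charge of solid reagent opened my reckoning: 24.0 mM stood against 70.0 mM of the three substrates together. So, if each substrate takes it up, I expected the supply of target to stop early.

all flasks: starting material 20 mM

| run | second substrate | third substrate | solid reagent | temperature | remark | time |
|---|---|---|---|---|---|---|
| alder | 40 mM | 10 mM | 24 mM | 5 °C | the very flask that is asked about, followed so far |  |
| oak | 40 mM | 10 mM | 24 mM | 11 °C | run made earlier |  |
| flask | 40.0 mM | 10.0 mM | 24.0 mM | 5 °C |  | 20 h |

| run | time / h | target / % |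
|---|---|---|
| alder | 1.33 | 6.7 |
| alder | 2.00 | 9.7 |
| alder | 4.00 | 21.0 |
| alder | 6.00 | 32.1 |
| alder | 10.0 | 29.6 |
| alder | 15.0 | 23.2 |
| oak | 1.33 | 6.9 |
| oak | 2.00 | 11.8 |
| oak | 4.00 | 23.6 |
| oak | 6.00 | 26.5 |
| oak | 10.0 | 15.5 |
| oak | 15.0 | 6.7 |

(standard deviation of a reading: 0.5 percentage points)

- solid reagent is a solid; its amount is given per volume of the solution
- target taken out counts as made
- what was read earlier has a scatter of 0.5 percentage points, one standard deviation
- at the start none of the solid reagent is in solution
- additions bring no volume worth counting

- Thursday's: at 20 h take out 90% of the target then present, then wait 20 h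
- Wednesday's: at 20 h raise the temperature by 15 K, then wait 20 h
- Tuesday's: at 20 h add starting material, 50.0% of the amount charged, then wait 20 h
- Monday's: change nothing and wait 20 h more

1. target, in percent of the starting material first charged, at 20 h
2. what to do for the largest gain in target; "none" if nothing gains more than 2 percentage points (Thursday's / Wednesday's / Tuesday's / Monday's / none)
3. target present, with what was taken out counted in, in percent of the starting material first charged, after Wednesday's
4. target present, with what was taken out counted in, in percent of the starting material first charged, after Tuesday's

The alder run did turn. From 10.0 h to 15.0 h it fell, so I read the tail constant, 0.0487 h⁻¹, the first-order rate of loss of target taken from two late readings. Between 4.00 h and 6.00 h that loss came to 3.1 percentage points at the peak reading, against a net gain of 11 points. So supply led then, but by 10.0 h it trailed, and the late readings are the ones to watch.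

Carried from the last reading, the constant gave me 18.2% at 20 h. Waiting 20 h more gave 6.86%. Thursday's gave 17.1%, which is still less than I started from, so I chose none. I took the supply to have stopped by then, so I put Tuesday's at the waiting value. The warmer oak run fell at 0.168 h⁻¹, 3.45 times faster, so I expected Wednesday's to lose even more.

The forecast gave 18%, Thursday's, 0.5% for Wednesday's and 13% for Tuesday's, noting that "the remaining reagent is doubtful"; it differs from mine on the choice and on Tuesday's.

    third substrate + coupling partner → third product (k = 99.0 M⁻¹ h⁻¹, Ea = 62.0 kJ mol⁻¹)
    second substrate + coupling partner → second product (k = 6.40 M⁻¹ h⁻¹, Ea = 61.0 kJ mol⁻¹)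
    target → over-reaction product (k = 0.0590 h⁻¹, Ea = 102 kJ mol⁻¹)
    starting material + coupling partner → target (k = 23.0 M⁻¹ h⁻¹, Ea = 57.0 kJ mol⁻¹)
    solid reagent ⇌ coupling partner, rate k5*(cs5 - [coupling partner]) while solid is left; crystals form when [coupling partner] > cs5 (solubility = 8.70 mM, k = 0.820 h⁻¹)
    (constants at 5 °C)

The flask gave 17.2% at 20 h, and the choice was none, with Thursday's at −1.2 points and Wednesday's ending at 0%. The solid reagent, the limiting reagent, stood at 0% after 10.0 h, with 55.9% of the starting material still free at 20.0 h. From the flask's own value, the tail constant gives 6.49% after 20 h more, and Tuesday's gave 5.29%. The same rule on the oak run gives 2.90% at 20 h, where that run stood at 3.58%.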